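Retrosynthesis: C7–OOH goes back to the C7=C8 alkene (ene reaction), C15–C17 to a lactone enolate, and H–C1 to a C1=C15 enoate. Then C1–C2 and C15–C16 are cut together, and last C13–C14. What remains is (2E,6E)-farnesol, 1-(trimethylsilyl)propyne, CO2 and MeI.
Enabling feature: the lactone carbonyl C16 sits on O3, next to the free tertiary C4–OH, and C2 is a plain CH2 beside C3. C16 can therefore be stored as the carbonyl of a five-membered C3/C4 cyclic carbonate and C2 as CH2I, which together make a 1,4-bis-electrophile C2–C3–O–C16.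
Forward: Cu–B addition turns a terminal C1≡C15 alkyne at the other chain end into a cis-1,2-dinucleophile. The 14-membered carbocycle (C1–C2) closes first, the δ-lactone (C15–C16) second, and C4–OH is released. Boron and the extra unsaturation are helpers that are removed again.
Stereochemistry: two Sharpless epoxidations with L-(+)-tartrate set C11/C12 and C4. C3 comes from SN2 inversion by the CO2-derived carbonate. C1 (conjugate reduction), C15 (methylation) and C7 (singlet oxygen) are controlled by the bicyclic framework.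

Key step: step 10

Remark: cembrane numbering is used. C1 = ring CH bearing C15, C2 = ring CH2, C3 = CH–O(lactone), C4 = C(OH)CH3, C7 = CH–OOH, C8 = C(=CH2), C11/C12 = epoxide, C15 = CH(CH3), C16 = lactone C=O, C17 = methyl on C15.
Assumption: outer-face attack of singlet oxygen on C7=C8 of 18 is taken to give 7R, because the target is the expected photooxygenation product of 18.

Step 1
Reactants: 1 (2E,6E)-farnesol
Product: 2 (2E,6E)-farnesyl tert-butyldimethylsilyl ether
Conditions: TBSCl, imidazole, DMF, rt
Reagents that add atoms: tert-butyldimethylsilyl chloride, CC(C)(C)[Si](C)(C)Cl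
Why: Silyl ether protection of the primary allylic alcohol masks C2–OH so that only the later C13–OH can direct the first epoxidation, and no stereocentre is formed.

Step 2
Reactants: 2 (2E,6E)-farnesyl tert-butyldimethylsilyl ether
Product: 3 (2E,6E,10E)-12-(tert-butyldimethylsilyloxy)-2,6,10-trimethyldodeca-2,6,10-trien-1-ol
Conditions: SeO2 (cat.), t-BuOOH, salicylic acid (cat.), CH2Cl2, 0 °C to rt
Reagents that add atoms: tert-butyl hydroperoxide, CC(C)(C)OO
Why: Selenium dioxide allylic oxidation (ene reaction, then [2,3]-shift) attacks the most electron-rich, terminal trisubstituted alkene and oxidises its E methyl group, which becomes C13 while C11=C12 stays E.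

Step 3
Reactants: 3 (2E,6E,10E)-12-(tert-butyldimethylsilyloxy)-2,6,10-trimethyldodeca-2,6,10-trien-1-ol
Product: 4 [(2S,3S)-3-[(3E,7E)-9-(tert-butyldimethylsilyloxy)-3,7-dimethylnona-3,7-dienyl]-2-methyloxiran-2-yl]methanol
Conditions: Ti(OiPr)4 (cat.), L-(+)-diethyl tartrate (cat.), t-BuOOH, 4 Å molecular sieves, CH2Cl2, −20 °C
Reagents that add atoms: tert-butyl hydroperoxide, CC(C)(C)OO
Why: The Sharpless asymmetric epoxidation is directed by the only free allylic alcohol and is therefore site-selective for C11=C12, and the L-(+)-tartrate sets 11S,12S by reagent control.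

Step 4
Reactants: 4 epoxy alcohol; 5 1-(trimethylsilyl)propyne
Product: 8 C11–C12 epoxide bearing the C2 OTBS group plus the C1≡C15–SiMe3 alkyne, via lithiated propyne 6 (not isolated), via triflate 7 (not isolated)
Conditions: 4, Tf2O, 2,6-lutidine, CH2Cl2, −78 °C; crude 7 added to 5/n-BuLi, THF–DMPU, −78 °C
Reagents that add atoms: none
Why: SN2 alkylation of a propargylic lithium reagent with a primary triflate forms C13–C14 at −78 °C, where the very reactive triflate should be consumed before the trisubstituted oxirane can open, and the epoxide stereocentres are not touched.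

Step 5
Reactants: 8 silyl ether/silyl alkyne
Product: 9 (2E,6E)-9-[(2S,3S)-3-(but-3-ynyl)-3-methyloxiran-2-yl]-3,7-dimethylnona-2,6-dien-1-ol
Conditions: Bu4NF (2.5 equiv), THF, 0 °C to rt
Reagents that add atoms: none
Why: Fluoride-induced desilylation cleaves both the O–Si and the alkynyl C–Si bond, so one operation frees the allylic alcohol for the second epoxidation and the terminal alkyne for the key step.

Step 6
Reactants: 9 epoxy enynol
Product: 10 [(2S,3S)-3-[(E)-6-[(2S,3S)-3-(but-3-ynyl)-3-methyloxiran-2-yl]-4-methylhex-3-enyl]-3-methyloxiran-2-yl]methanol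
Conditions: Ti(OiPr)4 (cat.), L-(+)-diethyl tartrate (cat.), t-BuOOH, 4 Å molecular sieves, CH2Cl2, −20 °C
Reagents that add atoms: tert-butyl hydroperoxide, CC(C)(C)OO
Why: A second Sharpless asymmetric epoxidation acts only on the allylic C3=C4 alkene, and L-(+)-tartrate gives the (3S,4S)-epoxide by reagent control, whose C4–O bond is kept to the end.

Step 7
Reactants: 10 bis-epoxy alcohol
Product: 11 (4R)-4-[(2S,5E)-8-[(2S,3S)-3-(but-3-ynyl)-3-methyloxiran-2-yl]-2-hydroxy-6-methyloct-5-en-2-yl]-1,3-dioxolan-2-one
Conditions: CO2 (1 atm), Cs2CO3 (0.5 equiv), 3 Å molecular sieves, DMF, 40 °C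
Reagents that add atoms: carbon dioxide, O=C=O
Why: In this carboxylative opening of a 2,3-epoxy alcohol the cesium alkoxide at C2 takes up CO2 and the carbonate oxygen opens the oxirane at C3 (5-exo-tet, SN2) with inversion, which sets 3R, keeps 4S and brings in C16, while the isolated C11–C12 epoxide has no such neighbour and stays intact.

Step 8
Reactants: 11 C2/C3 carbonate with free C4–OH
Product: 13 tosylate of the C3/C4 carbonate, via carbonate isomer 12 (not isolated)
Conditions: TsCl, Et3N, DBU (0.2 equiv), DMAP (cat.), CH2Cl2, 0 °C to rt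
Reagents that add atoms: 4-toluenesulfonyl chloride, Cc1ccc(cc1)S(=O)(=O)Cl
Why: Base-mediated transcarbonation equilibrates 11 with its C3/C4 isomer 12, and only 12 offers an unhindered primary alcohol, so sulfonylation drains the equilibrium (Curtin–Hammett situation) while the acyl shifts occur at oxygen and leave C3 and C4 untouched.

Step 9
Reactants: 13 tosylate
Product: 14 (4S,5S)-5-[(E)-6-[(2S,3S)-3-(but-3-ynyl)-3-methyloxiran-2-yl]-4-methylhex-3-enyl]-4-(iodomethyl)-5-methyl-1,3-dioxolan-2-one
Conditions: NaI, acetone, reflux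
Reagents that add atoms: sodium iodide, [Na+].[I-]
Why: The Finkelstein reaction (SN2 at primary C2, driven by precipitation of the sulfonate salt) installs the soft leaving group under neutral conditions that spare carbonate, epoxide and alkyne.

Step 10
Reactants: 14 iodomethyl cyclic carbonate with terminal alkyne
Product: 16 (3R,4S,7E,11S,12S)-11,12-epoxy-4-hydroxy-17-norcembra-1(15),7-dien-16,3-olide, via alkenylboronate 15 (not isolated)
Conditions: (SIMes)CuCl (1.2 equiv; SIMes = 1,3-dimesitylimidazolidin-2-ylidene), NaOtBu (1.2 equiv), B2pin2 (1.2 equiv), THF, rt; 14 added over 12 h (final 1 mM); then NaOtBu (1.2 equiv), 50 °C; aq NH4Cl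
Reagents that add atoms: none
Why: Proposed new method: (SIMes)Cu–Bpin, preformed from (SIMes)CuCl, NaOtBu and B2pin2, adds syn across the terminal alkyne with boron on C15 and copper on C1, the persistent alkenylcopper displaces the C2 iodide (14-exo-tet closure of the carbocycle) to give 15, and the second charge of NaOtBu regenerates (SIMes)CuOtBu, which exchanges boron for copper at C15 so that the new alkenylcopper attacks the carbonate carbonyl C16 (6-exo-trig closure of the lactone) and expels the tertiary C4 alkoxide. The closest known reaction types are the copper-catalysed intramolecular alkylboration of alkynes with alkyl halides and the copper-catalysed carboxylation of alkenylboronates with CO2, joined here in one flask with a cyclic carbonate in the role of CO2 and B2pin2 as the two-electron reductant. No stereocentre is formed: syn addition and retention in both substitutions place C2 and C16 cis on C1=C15, as the six-membered ring demands, and C3, C4, C11 and C12 are not touched. The step needs chemoselectivity for the alkyne (the trisubstituted alkene and epoxide do not insert into Cu–B, and boron goes to the terminal carbon), the right pairing of the ends (soft alkenylcopper prefers C–I to the carbonate, and C15 becomes nucleophilic only after C1–C2 exists) and ring closure instead of oligomerisation (slow addition into excess Cu–Bpin at high dilution, with no fast unimolecular decay channel for the organocopper, unlike a C2 radical, which would close onto C7=C8). If the C3 alkoxide is expelled instead, the seven-membered lactone on O4 should translactonise under the alkoxide conditions to the δ-lactone with the free tertiary alcohol.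

Step 11
Reactants: 16 unsaturated δ-lactone
Product: 17 (1R,3R,4S,7E,11S,12S)-11,12-epoxy-4-hydroxy-17-norcembr-7-en-16,3-olide
Conditions: Cu(OAc)2·H2O (5 mol %), 1,2-bis(diphenylphosphino)benzene (5 mol %), (EtO)2MeSiH, t-BuOH, toluene, rt
Reagents that add atoms: none
Why: Copper hydride conjugate reduction of a β,β-disubstituted unsaturated lactone leaves the isolated alkene and the epoxide alone, and hydride should reach C1 from the outer face, opposite the C3–C4 bond and the macrocyclic loop, which places the C14 chain cis to C4 on the lactone (1R).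

Step 12
Reactants: 17 saturated lactone
Product: 18 (1R,3R,4S,7E,11S,12S,15S)-11,12-epoxy-4-hydroxycembr-7-en-16,3-olide
Conditions: LiN(iPr)2 (2.2 equiv), THF, −78 °C; MeI, −78 °C to −40 °C
Reagents that add atoms: iodomethane, CI
Why: In this lactone enolate alkylation (the C4 alkoxide is a spectator) MeI approaches anti to the adjacent C14 chain, which gives the trans, all-equatorial 15S methyl group that is also the thermodynamic epimer.

Step 13
Reactants: 18 C7=C8 alkene
Product: 19 target hydroperoxide CNP0319766.1
Conditions: O2, tetraphenylporphyrin (cat.), visible light, CH2Cl2, −20 °C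
Reagents that add atoms: dioxygen, O=O
Why: The Schenck ene reaction of singlet oxygen with the only remaining alkene copies the presumed biogenesis: oxygen binds C7 from the outer face of the macrocycle (7R), and hydrogen is taken from the C19 methyl on the more crowded alkene side (cis effect) to give the exocyclic C8=CH2, with the C8 hydroperoxide as the regioisomer to be separated.

Compound list
1 | (2E,6E)-farnesol | OC/C=C(\C)CC/C=C(\C)CCC=C(C)C | starting material
2 | (2E,6E)-farnesyl tert-butyldimethylsilyl ether | CC(C)(C)[Si](C)(C)OC/C=C(\C)CC/C=C(\C)CCC=C(C)C | intermediate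
3 | (2E,6E,10E)-12-(tert-butyldimethylsilyloxy)-2,6,10-trimethyldodeca-2,6,10-trien-1-ol | CC(C)(C)[Si](C)(C)OC/C=C(\C)CC/C=C(\C)CC/C=C(\C)CO | intermediate
4 | [(2S,3S)-3-[(3E,7E)-9-(tert-butyldimethylsilyloxy)-3,7-dimethylnona-3,7-dienyl]-2-methyloxiran-2-yl]methanol | CC(C)(C)[Si](C)(C)OC/C=C(\C)CC/C=C(\C)CC[C@@H]1O[C@@]1(C)CO | intermediate
5 | 1-(trimethylsilyl)propyne | CC#C[Si](C)(C)C | starting material
6 | 3-lithio-1-(trimethylsilyl)propyne | [Li]CC#C[Si](C)(C)C | intermediate
7 | trifluoromethanesulfonate of 4 | CC(C)(C)[Si](C)(C)OC/C=C(\C)CC/C=C(\C)CC[C@@H]1O[C@@]1(C)COS(=O)(=O)C(F)(F)F | intermediate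
8 | tert-butyldimethylsilyl ether of (2E,6E)-3,7-dimethyl-9-[(2S,3S)-3-methyl-3-(4-trimethylsilylbut-3-ynyl)oxiran-2-yl]nona-2,6-dien-1-ol | CC(C)(C)[Si](C)(C)OC/C=C(\C)CC/C=C(\C)CC[C@@H]1O[C@@]1(C)CCC#C[Si](C)(C)C | intermediate
9 | (2E,6E)-9-[(2S,3S)-3-(but-3-ynyl)-3-methyloxiran-2-yl]-3,7-dimethylnona-2,6-dien-1-ol | OC/C=C(\C)CC/C=C(\C)CC[C@@H]1O[C@@]1(C)CCC#C | intermediate
10 | [(2S,3S)-3-[(E)-6-[(2S,3S)-3-(but-3-ynyl)-3-methyloxiran-2-yl]-4-methylhex-3-enyl]-3-methyloxiran-2-yl]methanol | OC[C@@H]1O[C@@]1(C)CC/C=C(\C)CC[C@@H]2O[C@@]2(C)CCC#C | intermediate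
11 | (4R)-4-[(2S,5E)-8-[(2S,3S)-3-(but-3-ynyl)-3-methyloxiran-2-yl]-2-hydroxy-6-methyloct-5-en-2-yl]-1,3-dioxolan-2-one | O=C1OC[C@@H](O1)[C@@](C)(O)CC/C=C(\C)CC[C@@H]2O[C@@]2(C)CCC#C | intermediate
12 | (4R,5S)-5-[(E)-6-[(2S,3S)-3-(but-3-ynyl)-3-methyloxiran-2-yl]-4-methylhex-3-enyl]-4-(hydroxymethyl)-5-methyl-1,3-dioxolan-2-one | OC[C@H]1OC(=O)O[C@@]1(C)CC/C=C(\C)CC[C@@H]2O[C@@]2(C)CCC#C | intermediate
13 | 4-toluenesulfonate of 12 | Cc1ccc(cc1)S(=O)(=O)OC[C@H]1OC(=O)O[C@@]1(C)CC/C=C(\C)CC[C@@H]2O[C@@]2(C)CCC#C | intermediate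
14 | (4S,5S)-5-[(E)-6-[(2S,3S)-3-(but-3-ynyl)-3-methyloxiran-2-yl]-4-methylhex-3-enyl]-4-(iodomethyl)-5-methyl-1,3-dioxolan-2-one | IC[C@H]1OC(=O)O[C@@]1(C)CC/C=C(\C)CC[C@@H]2O[C@@]2(C)CCC#C | intermediate
15 | 14-membered carbocycle with C3/C4 cyclic carbonate, (7E)-alkene, (11S,12S)-epoxide and exocyclic (Z)-C1=C15H–Bpin | C1[C@H]2OC(=O)O[C@@]2(C)CC/C=C(\C)CC[C@@H]3O[C@@]3(C)CC/C1=C/B4OC(C)(C)C(C)(C)O4 | intermediate
16 | (3R,4S,7E,11S,12S)-11,12-epoxy-4-hydroxy-17-norcembra-1(15),7-dien-16,3-olide | O=C1C=C2C[C@@H](O1)[C@@](C)(O)CC/C=C(\C)CC[C@@H]3O[C@@]3(C)CC2 | intermediate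
17 | (1R,3R,4S,7E,11S,12S)-11,12-epoxy-4-hydroxy-17-norcembr-7-en-16,3-olide | O=C1C[C@H]2C[C@@H](O1)[C@@](C)(O)CC/C=C(\C)CC[C@@H]3O[C@@]3(C)CC2 | intermediate
18 | (1R,3R,4S,7E,11S,12S,15S)-11,12-epoxy-4-hydroxycembr-7-en-16,3-olide | O=C1[C@@H](C)[C@H]2C[C@@H](O1)[C@@](C)(O)CC/C=C(\C)CC[C@@H]3O[C@@]3(C)CC2 | intermediate
19 | (1R,3R,4S,7R,11S,12S,15S)-11,12-epoxy-7-hydroperoxy-4-hydroxycembr-8(19)-en-16,3-olide (CNP0319766.1) | C=C1CC[C@@H]2O[C@@]2(C)CC[C@@H]2C[C@@H](OC(=O)[C@H]2C)[C@@](C)(O)CC[C@H]1OO | target

Total steps: 13. Longest linear sequence: 13 steps (from 1).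

Steps most likely to fail

Step 10. The boron-to-copper exchange at C15, or the attack of the alkenylcopper on the carbonate, may stall. Attack of tert-butoxide on the carbonate, or borylation of the C–I bond, may also compete with ring closure.
Fallback (from 14, back at 16): the copper-mediated intramolecular alkylboration, a known reaction type, is stopped before the second charge of NaOtBu and 15 is isolated. Iododeboronation with N-iodosuccinimide in MeCN gives, with retention, the alkenyl iodide F1. K2CO3 in MeOH removes the carbonate to give the iodo diol F2. Carbonylative lactonization with the zerovalent palladium complex Pd(PPh3)4, CO (1 atm) and Et3N in THF is a known route from (Z)-iodo homoallylic alcohols to unsaturated δ-lactones. It closes C15–C16 and gives 16.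

Step 11. Hydride transfer to the hindered β-carbon may be slow, or delivery to the inner face of C1 may erode the facial selectivity.
Fallback (from 16, back at 17): the reduction is changed from hydride addition to electron transfer with Mg in MeOH at 0 °C to rt. C1 is then protonated from the open outer face. Any lactone opened by Mg(OMe)2 appears as the hydroxy methyl ester F3, which is closed again with catalytic DBU in toluene at 80 °C to give 17.

Step 4. Substitution next to the fully substituted epoxide carbon may be slow, so that opening of the oxirane or decay of the triflate competes.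
Fallback (from 4, back at 8): the bond is made one carbon further out, at an unhindered centre. Parikh–Doering oxidation (SO3·pyridine, DMSO, Et3N) gives the epoxy aldehyde F4, and Wittig methylenation (Ph3P=CH2) gives the vinyl epoxide F5. Hydroboration with 9-BBN, which is selective for the monosubstituted alkene, followed by NaBO3 gives the alcohol F6. An Appel reaction (I2, PPh3, imidazole) gives the iodide F7. LiC≡CSiMe3 in THF–DMPU then forms C14–C1 to give 8.

Further compounds
F1 | step 10 | macrocyclic C3/C4 carbonate with exocyclic (Z)-C1=C15H–I | C1[C@H]2OC(=O)O[C@@]2(C)CC/C=C(\C)CC[C@@H]3O[C@@]3(C)CC/C1=C/I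
F2 | step 10 | macrocyclic (3R,4S)-diol with exocyclic (Z)-C1=C15H–I | C1[C@@H](O)[C@@](C)(O)CC/C=C(\C)CC[C@@H]2O[C@@]2(C)CC/C1=C/I
F3 | step 11 | methyl ester of the ring-opened hydroxy acid of 17 | COC(=O)C[C@H]1C[C@@H](O)[C@@](C)(O)CC/C=C(\C)CC[C@@H]2O[C@@]2(C)CC1
F4 | step 4 | epoxy aldehyde from 4 | CC(C)(C)[Si](C)(C)OC/C=C(\C)CC/C=C(\C)CC[C@@H]1O[C@@]1(C)C=O
F5 | step 4 | vinyl epoxide | CC(C)(C)[Si](C)(C)OC/C=C(\C)CC/C=C(\C)CC[C@@H]1O[C@@]1(C)C=C
F6 | step 4 | homologous primary alcohol (C14–OH) | CC(C)(C)[Si](C)(C)OC/C=C(\C)CC/C=C(\C)CC[C@@H]1O[C@@]1(C)CCO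
F7 | step 4 | primary iodide (C14–I) | CC(C)(C)[Si](C)(C)OC/C=C(\C)CC/C=C(\C)CC[C@@H]1O[C@@]1(C)CCI
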